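**Retrosynthetic overview**

1. ent-Abyssinone III ⇒ open the O1–C2 bond of ring C to the free (E)-2',4'-dihydroxychalcone; forward, a catalyst-controlled 6-endo oxa-Michael closure (the bond chalcone isomerase makes) sets C2 in the last step.
2. Chalcone ⇒ cut Cα=Cβ to 2',4'-dihydroxyacetophenone and 2,2-dimethyl-8-prenyl-2H-chromene-6-carbaldehyde (Claisen–Schmidt, no protecting groups).
3. Chromene aldehyde ⇒ open the pyran O–CMe2 bond to 4-hydroxy-3,5-diprenylbenzaldehyde; forward, dehydrogenative prenylphenol-to-chromene cyclization through an o-quinone methide.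
4. Diprenyl aldehyde ⇒ cut both aryl–CH2 bonds to 3,5-dibromo-4-hydroxybenzaldehyde and prenylboronic acid pinacol ester (double Suzuki–Miyaura coupling).
5. Ring order: chromene ring first (step 2), ring C last (step 4), so the oxidant never meets the C2–H of a 4'-hydroxyflavanone and the stereocentre never meets base.

Assumption: compound numbers follow the forward route, and compound 2 and the thiourea catalyst are bought.

**Route**

Step 1
Reactants: 1 3,5-dibromo-4-hydroxybenzaldehyde; 2 prenylboronic acid pinacol ester [4,4,5,5-tetramethyl-2-(3-methylbut-2-en-1-yl)-1,3,2-dioxaborolane] (2.6 equiv)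
Product: 4 4-hydroxy-3,5-bis(3-methylbut-2-en-1-yl)benzaldehyde, via monoprenyl bromophenol 3 (not isolated)
Conditions: PdCl2(IPent)(3-chloropyridine) (4 mol%; IPent = 1,3-bis[2,6-di(pentan-3-yl)phenyl]imidazol-2-ylidene), 5 M aq. KOH, THF, 70 °C
Reagents that add atoms: none
Why: Double Suzuki–Miyaura sp2–sp3 coupling in which the allylpalladium aryl intermediate equilibrates through its η3 form and the bulky IPent ligand forces reductive elimination at the unsubstituted terminus, so the linear prenyl group (not 1,1-dimethylallyl) is installed twice, while hydroxide keeps the substrate as a phenoxide whose aldehyde is a poor electrophile for allylboration; no stereocentre is formed.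

Step 2
Reactants: 4 4-hydroxy-3,5-bis(3-methylbut-2-en-1-yl)benzaldehyde
Product: 6 2,2-dimethyl-8-(3-methylbut-2-en-1-yl)-2H-chromene-6-carbaldehyde, via o-quinone methide 5 (not isolated)
Conditions: DDQ (1.1 equiv), toluene, 80 °C
Reagents that add atoms: none
Why: Biomimetic dehydrogenative cyclization of an ortho-prenylphenol, in which DDQ removes hydride from the benzylic–allylic CH2 to give o-quinone methide 5 and its (Z)-oxatriene closes by oxa-6π electrocyclization to the 2,2-dimethyl-2H-chromene; only one prenyl group can cyclize because there is one phenol oxygen, and the remaining prenyl group on the now non-phenolic ring is much slower to oxidize; no stereocentre is formed.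

Step 3
Reactants: 6 2,2-dimethyl-8-(3-methylbut-2-en-1-yl)-2H-chromene-6-carbaldehyde; 7 1-(2,4-dihydroxyphenyl)ethan-1-one (2',4'-dihydroxyacetophenone)
Product: 9 (2E)-1-(2,4-dihydroxyphenyl)-3-[2,2-dimethyl-8-(3-methylbut-2-en-1-yl)-2H-chromen-6-yl]prop-2-en-1-one, via aldol adduct 8 (not isolated)
Conditions: KOH (60% aq., 10 equiv), EtOH, 0 °C to rt, 48 h
Reagents that add atoms: none
Why: Claisen–Schmidt (crossed aldol) condensation, in which the ketone enolate adds to the non-enolizable, non-phenolic aldehyde 6 and aldol adduct 8 loses water by E1cB to the thermodynamic (E)-enone; chromene and prenyl groups are inert to hydroxide and the chalcone is freed on acidification; the carbinol centre of 8 is destroyed again.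

Step 4
Reactants: 9 (2E)-1-(2,4-dihydroxyphenyl)-3-[2,2-dimethyl-8-(3-methylbut-2-en-1-yl)-2H-chromen-6-yl]prop-2-en-1-one
Product: 10 ent-abyssinone III [(2R)-2-[2,2-dimethyl-8-(3-methylbut-2-en-1-yl)-2H-chromen-6-yl]-7-hydroxy-2,3-dihydro-4H-chromen-4-one]
Conditions: 1-[3,5-bis(trifluoromethyl)phenyl]-3-[(8α,9S)-6'-methoxycinchonan-9-yl]thiourea (quinine-derived, 20 mol%), toluene/CH2Cl2 9:1, 0 °C, stopped at about 80% conversion, filtered through silica with 1% AcOH in the eluent, chalcone recycled
Reagents that add atoms: none
Why: Proposed new method: the thiourea N–H pair binds the chalcone carbonyl (breaking the 2'-OH···O=C chelate, holding the enone s-trans and raising its electrophilicity) while the quinuclidine acts as general base on the 2'-OH, so the phenol oxygen adds 6-endo-trig to the Re face of C-β inside the chiral pocket and the enol is protonated at C-3 by the quinuclidinium, which sets C-2 as R under catalyst control (sense assigned by analogy and to be confirmed on the first run by CD, negative Cotton effect near 330 nm for 2R; the quinidine-derived pseudoenantiomer gives the mirror image); the closest known reaction type is the enantioselective intramolecular oxa-Michael addition of 2'-hydroxychalcones carrying an α-alkoxycarbonyl activating group under the same cinchona thiourea catalysis, together with aminothiourea-catalysed cycloetherification of phenols onto simple enones; because the closure is reversible the reaction is run cold and stopped before equilibrium so the kinetic ee is kept.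

**Compound list**

1 | 3,5-dibromo-4-hydroxybenzaldehyde | O=Cc1cc(Br)c(O)c(Br)c1 | starting material
2 | 4,4,5,5-tetramethyl-2-(3-methylbut-2-en-1-yl)-1,3,2-dioxaborolane (prenylboronic acid pinacol ester) | CC(C)=CCB1OC(C)(C)C(C)(C)O1 | starting material
3 | 3-bromo-4-hydroxy-5-(3-methylbut-2-en-1-yl)benzaldehyde (monoprenyl bromophenol, not isolated) | CC(C)=CCc1cc(C=O)cc(Br)c1O | intermediate
4 | 4-hydroxy-3,5-bis(3-methylbut-2-en-1-yl)benzaldehyde | CC(C)=CCc1cc(C=O)cc(CC=C(C)C)c1O | intermediate
5 | 5-(3-methylbut-2-en-1-yl)-3-[(Z)-3-methylbut-2-en-1-ylidene]-4-oxocyclohexa-1,5-diene-1-carbaldehyde (o-quinone methide, not isolated) | CC(C)=C/C=C1\C(=O)C(CC=C(C)C)=CC(C=O)=C1 | intermediate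
6 | 2,2-dimethyl-8-(3-methylbut-2-en-1-yl)-2H-chromene-6-carbaldehyde | CC(C)=CCc1cc(C=O)cc2c1OC(C)(C)C=C2 | intermediate
7 | 1-(2,4-dihydroxyphenyl)ethan-1-one | CC(=O)c1ccc(O)cc1O | starting material
8 | 1-(2,4-dihydroxyphenyl)-3-[2,2-dimethyl-8-(3-methylbut-2-en-1-yl)-2H-chromen-6-yl]-3-hydroxypropan-1-one (racemic aldol adduct, not isolated) | CC(C)=CCc1cc(C(O)CC(=O)c2ccc(O)cc2O)cc2c1OC(C)(C)C=C2 | intermediate
9 | (2E)-1-(2,4-dihydroxyphenyl)-3-[2,2-dimethyl-8-(3-methylbut-2-en-1-yl)-2H-chromen-6-yl]prop-2-en-1-one | CC(C)=CCc1cc(/C=C/C(=O)c2ccc(O)cc2O)cc2c1OC(C)(C)C=C2 | intermediate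
10 | ent-abyssinone III, (2R)-2-[2,2-dimethyl-8-(3-methylbut-2-en-1-yl)-2H-chromen-6-yl]-7-hydroxy-2,3-dihydro-4H-chromen-4-one | CC(C)=CCc1cc([C@H]2CC(=O)c3ccc(O)cc3O2)cc2c1OC(C)(C)C=C2 | target

**Summary**

Total step count: 4. Longest linear sequence: 4 steps (1 → 4 → 6 → 9 → 10).

**Steps most likely to fail, with fallbacks**

Step 4 is the most likely to fail. The enone is unactivated, the acidic 4'-OH can tie up the amine of the catalyst, the closure is reversible so ee erodes near equilibrium, and the sense of induction is untested on this substrate class. The fallback sets out from 9 and comes back at 10. Chalcone 9 is cyclized without stereocontrol (NaOAc, EtOH, reflux, unreacted chalcone recycled) to the racemic flavanone F1. F1 is then resolved kinetically by Noyori–Ikariya transfer hydrogenation with RuCl[(S,S)-TsDPEN](p-cymene) (2 mol%), HCO2H/Et3N 5:2, EtOAc, rt, to about 55% conversion. The (S,S) catalyst delivers hydride in the 4S sense and anti to the aryl group, so it consumes the 2S enantiomer as the cis-(2S,4S)-flavan-4-ol F2. The unreacted 2R ketone is separated by chromatography and is compound 10; the ceiling is 50% yield.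

Step 1 is second. The second coupling must occur on an electron-rich bromophenoxide, and prenyl transfer can give the branched isomer, attack the aldehyde, or be lost to protodeboronation. The fallback sets out from 1 and comes back at 6. Compound 1 is coupled with only 1.05 equiv of 2 (same catalyst, 50 °C) and the monoprenyl bromophenol 3 is isolated. The chromene is then closed first with DDQ (toluene, 80 °C) to 8-bromo-2,2-dimethyl-2H-chromene-6-carbaldehyde F3. The second prenyl group is installed on this neutral aryl bromide by Stille coupling with tributyl(3-methylbut-2-en-1-yl)stannane, Pd(PPh3)4, DMF, 100 °C, a reagent that does not add to the aldehyde, giving 6.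

Step 3 is third. Under hydroxide the ketone carries two phenoxides, so enolization is slow and yields of unprotected 2',4'-dihydroxychalcones are often modest. The fallback sets out from 7 and comes back at 9. The non-chelated 4-OH of 7 is protected selectively (chloromethyl methyl ether, K2CO3, acetone, rt) to give 1-[2-hydroxy-4-(methoxymethoxy)phenyl]ethan-1-one F4. F4 is condensed with 6 (KOH, EtOH, rt) to the 4'-O-methoxymethyl chalcone F5. The acetal is cleaved with 3 M HCl in MeOH at 40 °C to give 9.

**Further compounds**

F1 | step 4 | racemic 2-[2,2-dimethyl-8-(3-methylbut-2-en-1-yl)-2H-chromen-6-yl]-7-hydroxy-2,3-dihydro-4H-chromen-4-one | CC(C)=CCc1cc(C2CC(=O)c3ccc(O)cc3O2)cc2c1OC(C)(C)C=C2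
F2 | step 4 | (2S,4S)-2-[2,2-dimethyl-8-(3-methylbut-2-en-1-yl)-2H-chromen-6-yl]-3,4-dihydro-2H-chromene-4,7-diol | CC(C)=CCc1cc([C@@H]2C[C@H](O)c3ccc(O)cc3O2)cc2c1OC(C)(C)C=C2
F3 | step 1 | 8-bromo-2,2-dimethyl-2H-chromene-6-carbaldehyde | CC1(C)C=Cc2cc(C=O)cc(Br)c2O1
F4 | step 3 | 1-[2-hydroxy-4-(methoxymethoxy)phenyl]ethan-1-one | CC(=O)c1ccc(OCOC)cc1O
F5 | step 3 | (2E)-3-[2,2-dimethyl-8-(3-methylbut-2-en-1-yl)-2H-chromen-6-yl]-1-[2-hydroxy-4-(methoxymethoxy)phenyl]prop-2-en-1-one | CC(C)=CCc1cc(/C=C/C(=O)c2ccc(OCOC)cc2O)cc2c1OC(C)(C)C=C2
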